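**Retrosynthetic overview**
1. The plan rests on the C4 carbonyl of the pyranone (ring C). It lies between C4a of ring A and C3, so it is cut out as CO. C3 and C2 then belong to a terminal aryl alkyne carrying ring B, and O1–C2 forms when the C8a phenol adds to the resulting ynone.
2. Late disconnections are the O5 and O7 MOM acetals, the O3–prenyl bond (Williamson), and the C3–O bond (C3 lithiation, borylation and oxidation of the flavone).
3. Rings A and B are bought. Ring C is the only ring formed, in one operation from an o-acetoxyaryl iodide, 1-ethynyl-4-(prenyloxy)benzene and CO.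
4. The iodide comes from mirror-symmetric 2-methoxy-5-(MOM-oxy)resorcinol, whose two free ring positions are equivalent, so iodination has one possible outcome. In an unsymmetrical 2-methoxy-3,5-bis(MOM-oxy)phenol the positions ortho and para to OH are each activated by three oxygens. Iodine then sits between the MOM-blocked O5 and the oxygen next to OMe, which fixes the 8-methoxy pattern, and O7 is re-protected after the annulation.
5. The symmetric resorcinol comes from 2-methoxyresorcinol by sterically controlled C–H borylation/oxidation at C5. The alkyne comes from 4-hydroxybenzaldehyde by prenylation and Ohira–Bestmann homologation.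

Key step: step 8

Remark on the chemistry: the target has no stereocentre and no stereogenic double bond (each prenyl alkene ends in CMe2). It is therefore achiral, the question of a single enantiomer does not arise, and no step needs stereocontrol.

Abbreviations: prenyl = 3-methylbut-2-en-1-yl; MOM = methoxymethyl; TBS = tert-butyldimethylsilyl; TIPS = triisopropylsilyl. Flavone numbering is used from step 8 on.

**Route**

Step 1
Reactants: 1 2-methoxybenzene-1,3-diol (2-methoxyresorcinol)
Product: 2 1,3-bis(tert-butyldimethylsilyloxy)-2-methoxybenzene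
Conditions: TBSCl (2.3 equiv), imidazole, DMF, rt
Reagents that add atoms: tert-butyldimethylsilyl chloride, CC(C)(C)[Si](C)(C)Cl
Why: Imidazole-promoted O-silylation of both phenols is a routine protection, and the bulky silyl ethers later shield C4 and C6 in the C–H borylation.

Step 2
Reactants: 2 1,3-bis(tert-butyldimethylsilyloxy)-2-methoxybenzene
Product: 4 3,5-bis(tert-butyldimethylsilyloxy)-4-methoxyphenol, via aryl pinacol boronate 3 (not isolated)
Conditions: [Ir(OMe)(cod)]2 (1.5 mol %), dtbpy (3 mol %), B2pin2 (1.0 equiv), THF, 80 °C; evaporate; Oxone, acetone–H2O, rt, 10 min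
Reagents that add atoms: bis(pinacolato)diboron, CC1(C)OB(OC1(C)C)B1OC(C)(C)C(C)(C)O1 (boryl group of 3); potassium peroxymonosulfate (active part of Oxone), [K+].[O-]S(=O)(=O)OO (phenol oxygen of 4)
Why: Iridium-catalysed aromatic C–H borylation is ruled by sterics, so in the symmetric 1,2,3-trisubstituted ring of 2 only C5–H (no ortho substituent) reacts, and the one-pot peroxymonosulfate oxidation of boronate 3 is fast and weakly acidic enough to leave the aryl silyl ethers intact.

Step 3
Reactants: 4 3,5-bis(tert-butyldimethylsilyloxy)-4-methoxyphenol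
Product: 5 1,3-bis(tert-butyldimethylsilyloxy)-2-methoxy-5-(methoxymethoxy)benzene
Conditions: MOMCl, iPr2NEt, CH2Cl2, 0 °C → rt
Reagents that add atoms: chloromethyl methyl ether, COCCl
Why: Williamson-type alkylation of the only free phenol with MOMCl and a hindered amine marks the oxygen that becomes O5 and makes it unable to cyclise later.

Step 4
Reactants: 5 1,3-bis(tert-butyldimethylsilyloxy)-2-methoxy-5-(methoxymethoxy)benzene
Product: 6 2-methoxy-5-(methoxymethoxy)benzene-1,3-diol
Conditions: TBAF (2.2 equiv), AcOH (2.2 equiv), THF, 0 °C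
Reagents that add atoms: none
Why: Fluoride-induced desilylation cleaves aryl silyl ethers rapidly, the acetic acid buffer keeps the air-sensitive resorcinol protonated, and the MOM acetal is inert to fluoride.

Step 5
Reactants: 6 2-methoxy-5-(methoxymethoxy)benzene-1,3-diol
Product: 8 4-iodo-2-methoxy-5-(methoxymethoxy)-1,3-phenylene diacetate, via iodoresorcinol 7 (not isolated)
Conditions: NIS (1.0 equiv), MeCN, −20 °C, dark; then pyridine, Ac2O, DMAP (cat.), 0 °C → rt
Reagents that add atoms: N-iodosuccinimide, O=C1CCC(=O)N1I; acetic anhydride, CC(=O)OC(C)=O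
Why: Electrophilic aromatic iodination can give only one monoiodide because C4 and C6 of 6 are related by the mirror plane through C2 and C5, the new iodine slows a second substitution, and immediate DMAP-catalysed acetylation turns the sensitive iodoresorcinol 7 into a stable, less electron-rich aryl iodide.

Step 6
Reactants: 9 4-hydroxybenzaldehyde; 10 prenyl bromide (1-bromo-3-methylbut-2-ene)
Product: 11 4-(prenyloxy)benzaldehyde
Conditions: K2CO3, DMF, rt
Reagents that add atoms: prenyl bromide (10), CC(C)=CCBr
Why: Williamson ether synthesis by SN2 attack of the phenoxide at the primary allylic bromide, for which O-alkylation in a polar aprotic medium is the normal outcome.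

Step 7
Reactants: 11 4-(prenyloxy)benzaldehyde
Product: 12 1-ethynyl-4-(prenyloxy)benzene
Conditions: dimethyl (1-diazo-2-oxopropyl)phosphonate, K2CO3, MeOH, rt
Reagents that add atoms: dimethyl (1-diazo-2-oxopropyl)phosphonate, COP(=O)(OC)C(=[N+]=[N-])C(C)=O
Why: In the Ohira–Bestmann homologation methanolysis frees the diazomethylphosphonate anion, which adds to the aldehyde, and loss of phosphate and nitrogen with a 1,2-shift gives the terminal alkyne under mild base that leaves the prenyl ether alone.

Step 8
Reactants: 8 4-iodo-2-methoxy-5-(methoxymethoxy)-1,3-phenylene diacetate; 12 1-ethynyl-4-(prenyloxy)benzene; 13 carbon monoxide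
Product: 16 7-hydroxy-8-methoxy-5-(methoxymethoxy)-4'-(prenyloxy)flavone, via ynone diacetate 14 (not isolated), via diethylamino enone 15 (not isolated)
Conditions: PdCl2(PPh3)2, dppp, thiourea (5 mol % each), CO (1 atm, balloon), Et2NH (10 equiv), DMF, 45 °C then 60 °C
Reagents that add atoms: carbon monoxide (13), [C-]#[O+]; diethylamine, CCNCC (amino group of 15 only, lost again on closure)
Why: Pd(0) inserts into the C–I bond of 8, which the two acetates keep less electron-rich than a free phenoxide, CO migratory insertion gives the aroylpalladium species, and transfer of the amine-generated acetylide of 12 with reductive elimination gives ynone 14 (bonds C4a–C4 and C4–C3). Diethylamine then removes both aryl acetates by aminolysis and adds to the ynone to give the β-amino enone 15, in which the C8a phenol attacks C2 and expels the amine (bond O1–C2). The closest known reaction type is the palladium-catalysed carbonylative annulation of o-iodophenols or their acetates with terminal alkynes in a secondary amine, that is a carbonylative Sonogashira coupling followed by oxa-Michael addition–elimination. The one ring formed, pyranone ring C, closes in the 6-endo sense, and no stereocentre is created. Flavone rather than aurone (5-exo) formation is secured by the secondary amine, since C2 is the only electrophilic carbon left in 15, and the 8-methoxy rather than 6-methoxy pattern is secured by the substrate, since the acyl carbon is flanked by the oxygen next to OMe on one side and by the O5 MOM ether, which cannot add, on the other. The CO atmosphere and the absence of copper disfavour coupling without CO uptake, and the low temperature is chosen so that Pd(0) and amine do not ionise the trisubstituted prenyl ether.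

Step 9
Reactants: 16 7-hydroxy-8-methoxy-5-(methoxymethoxy)-4'-(prenyloxy)flavone
Product: 17 8-methoxy-5,7-bis(methoxymethoxy)-4'-(prenyloxy)flavone
Conditions: MOMCl, iPr2NEt, CH2Cl2, 0 °C → rt
Reagents that add atoms: chloromethyl methyl ether, COCCl
Why: The acidic 7-OH (a vinylogous acid) is the only free hydroxyl and is alkylated by MOMCl and a hindered amine in a Williamson-type etherification, which removes the acidic proton before the lithiation.

Step 10
Reactants: 17 8-methoxy-5,7-bis(methoxymethoxy)-4'-(prenyloxy)flavone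
Product: 20 3-hydroxy-8-methoxy-5,7-bis(methoxymethoxy)-4'-(prenyloxy)flavone, via 3-lithioflavone 18 (not isolated), via flavon-3-ylboronate 19 (not isolated)
Conditions: LDA (1.5 equiv), THF, −78 °C; B(OMe)3 (3 equiv), −78 → 0 °C; AcOH, 30 % H2O2, 0 °C → rt
Reagents that add atoms: lithium diisopropylamide, [Li+].CC(C)[N-]C(C)C (lithium of 18); trimethyl borate, COB(OC)OC (boron group of 19); hydrogen peroxide, OO (O3 of 20)
Why: Carbonyl-directed deprotonation of flavones by LDA takes place at C3–H next to the coordinating C4 carbonyl, whereas C6–H between the MOM ethers needs an alkyllithium, and borate trapping followed by peroxide-induced 1,2-migration (boronate oxidation) gives the flavonol without touching the unactivated prenyl alkene.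

Step 11
Reactants: 20 3-hydroxy-8-methoxy-5,7-bis(methoxymethoxy)-4'-(prenyloxy)flavone; 10 prenyl bromide
Product: 21 8-methoxy-5,7-bis(methoxymethoxy)-3,4'-bis(prenyloxy)flavone
Conditions: prenyl bromide (1.2 equiv), K2CO3, DMF, rt
Reagents that add atoms: prenyl bromide (10), CC(C)=CCBr
Why: Williamson etherification of the acidic enolic 3-OH, the only free hydroxyl of 20, with the primary allylic bromide.

Step 12
Reactants: 21 8-methoxy-5,7-bis(methoxymethoxy)-3,4'-bis(prenyloxy)flavone
Product: 22 5,7-dihydroxy-8-methoxy-3,4'-bis(prenyloxy)flavone (target)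
Conditions: conc. HCl (cat.), MeOH–THF, rt to 40 °C, stopped as soon as the 7-O-MOM group is gone
Reagents that add atoms: none
Why: Acid-catalysed acetal exchange with methanol runs through the methoxymethyl oxocarbenium ion, which forms far more readily than the dimethylallyl cation, so both MOM groups should fall before the prenyl ethers ionise, the 5-O-MOM being further labilised by the peri carbonyl.

**Compound list**
1 | 2-methoxybenzene-1,3-diol (2-methoxyresorcinol) | COc1c(O)cccc1O | starting material
2 | 1,3-bis(tert-butyldimethylsilyloxy)-2-methoxybenzene | COc1c(O[Si](C)(C)C(C)(C)C)cccc1O[Si](C)(C)C(C)(C)C | intermediate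
3 | 2-[3,5-bis(tert-butyldimethylsilyloxy)-4-methoxyphenyl]-4,4,5,5-tetramethyl-1,3,2-dioxaborolane (formed in the flask) | COc1c(O[Si](C)(C)C(C)(C)C)cc(B2OC(C)(C)C(C)(C)O2)cc1O[Si](C)(C)C(C)(C)C | intermediate
4 | 3,5-bis(tert-butyldimethylsilyloxy)-4-methoxyphenol | COc1c(O[Si](C)(C)C(C)(C)C)cc(O)cc1O[Si](C)(C)C(C)(C)C | intermediate
5 | 1,3-bis(tert-butyldimethylsilyloxy)-2-methoxy-5-(methoxymethoxy)benzene | COCOc1cc(O[Si](C)(C)C(C)(C)C)c(OC)c(O[Si](C)(C)C(C)(C)C)c1 | intermediate
6 | 2-methoxy-5-(methoxymethoxy)benzene-1,3-diol | COCOc1cc(O)c(OC)c(O)c1 | intermediate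
7 | 4-iodo-2-methoxy-5-(methoxymethoxy)benzene-1,3-diol (formed in the flask) | COCOc1cc(O)c(OC)c(O)c1I | intermediate
8 | 4-iodo-2-methoxy-5-(methoxymethoxy)-1,3-phenylene diacetate | COCOc1cc(OC(C)=O)c(OC)c(OC(C)=O)c1I | intermediate
9 | 4-hydroxybenzaldehyde | O=Cc1ccc(O)cc1 | starting material
10 | prenyl bromide (1-bromo-3-methylbut-2-ene) | CC(C)=CCBr | starting material
11 | 4-(prenyloxy)benzaldehyde | CC(C)=CCOc1ccc(C=O)cc1 | intermediate
12 | 1-ethynyl-4-(prenyloxy)benzene | C#Cc1ccc(OCC=C(C)C)cc1 | intermediate
13 | carbon monoxide | [C-]#[O+] | starting material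
14 | 2-methoxy-5-(methoxymethoxy)-4-{3-[4-(prenyloxy)phenyl]prop-2-ynoyl}-1,3-phenylene diacetate (formed in the flask) | COCOc1cc(OC(C)=O)c(OC)c(OC(C)=O)c1C(=O)C#Cc1ccc(OCC=C(C)C)cc1 | intermediate
15 | 3-(diethylamino)-1-[2,4-dihydroxy-3-methoxy-6-(methoxymethoxy)phenyl]-3-[4-(prenyloxy)phenyl]prop-2-en-1-one (formed in the flask; C=C geometry not fixed and lost on closure) | COCOc1cc(O)c(OC)c(O)c1C(=O)C=C(N(CC)CC)c1ccc(OCC=C(C)C)cc1 | intermediate
16 | 7-hydroxy-8-methoxy-5-(methoxymethoxy)-4'-(prenyloxy)flavone | COCOc1cc(O)c(OC)c2oc(-c3ccc(OCC=C(C)C)cc3)cc(=O)c12 | intermediate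
17 | 8-methoxy-5,7-bis(methoxymethoxy)-4'-(prenyloxy)flavone | COCOc1cc(OCOC)c2c(=O)cc(-c3ccc(OCC=C(C)C)cc3)oc2c1OC | intermediate
18 | 3-lithio-8-methoxy-5,7-bis(methoxymethoxy)-4'-(prenyloxy)flavone (formed in the flask) | COCOc1cc(OCOC)c2c(=O)c([Li])c(-c3ccc(OCC=C(C)C)cc3)oc2c1OC | intermediate
19 | dimethyl [8-methoxy-5,7-bis(methoxymethoxy)-4'-(prenyloxy)flavon-3-yl]boronate (formed in the flask) | COCOc1cc(OCOC)c2c(=O)c(B(OC)OC)c(-c3ccc(OCC=C(C)C)cc3)oc2c1OC | intermediate
20 | 3-hydroxy-8-methoxy-5,7-bis(methoxymethoxy)-4'-(prenyloxy)flavone | COCOc1cc(OCOC)c2c(=O)c(O)c(-c3ccc(OCC=C(C)C)cc3)oc2c1OC | intermediate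
21 | 8-methoxy-5,7-bis(methoxymethoxy)-3,4'-bis(prenyloxy)flavone | COCOc1cc(OCOC)c2c(=O)c(OCC=C(C)C)c(-c3ccc(OCC=C(C)C)cc3)oc2c1OC | intermediate
22 | 5,7-dihydroxy-8-methoxy-3,4'-bis(prenyloxy)flavone (achiral) | COc1c(O)cc(O)c2c(=O)c(OCC=C(C)C)c(-c3ccc(OCC=C(C)C)cc3)oc12 | target

**Step count**
Total step count: 12.
Longest linear sequence: 10 (steps 1–5 and 8–12).

**Steps most likely to fail**

1. Step 8.
- What may go wrong: oxidative addition at a C–I bond between two ortho oxygen substituents may be slow, the more so once the amine has stripped the acetates. The aroylpalladium species may then be intercepted by diethylamine, coupling may proceed without CO uptake, and long heating may let palladium and amine remove the prenyl group.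
- Fallback (polar assembly of the ynone, without palladium or CO gas): it sets out from 5 and 12 and comes back at 15, and so at 16.
- Lithiation of 5 with s-BuLi/TMEDA in THF is directed by the MOM ether to one of the two equivalent ring positions. It is held at −78 °C to prevent O-to-C silyl migration, and it gives the aryllithium F1.
- Compound 12 is deprotonated with n-BuLi and acylated with N-methoxy-N-methylcarbamoyl chloride to give the Weinreb amide N-methoxy-N-methyl-3-[4-(prenyloxy)phenyl]prop-2-ynamide F2.
- Addition of F1 to F2 at −78 °C gives the bis-silylated ynone F3.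
- Diethylamine adds to F3 at rt to give the silylated diethylamino enone F4. TBAF/AcOH then frees the phenols to 15, which closes to 16.

2. Step 10.
- What may go wrong: deprotonation may be incomplete or stray to C6–H between the MOM ethers. The amide base may add at C2, the C3 anion may open the pyranone by expelling the C8a phenoxide on warming, and the C3–boron bond may be protonated before it is oxidised.
- Fallback (oxidation of the C2–C3 double bond instead of deprotonation, which needs a ring B substituent without an alkene): it sets out from 8 and 13 and comes back at 21.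
- Compound 8 is annulated as in step 8 with commercial 1-(benzyloxy)-4-ethynylbenzene F5 to give 4'-benzyloxy-7-hydroxy-8-methoxy-5-(methoxymethoxy)flavone F6.
- MOMCl/iPr2NEt gives the bis-MOM ether F7.
- Dimethyldioxirane in acetone–CH2Cl2 at 0 °C oxidises C2–C3, and contact with silica gives the flavonol F8.
- Hydrogenolysis (H2, Pd/C, EtOAc) frees the 4'-phenol to give the 3,4'-diol F9.
- Double Williamson etherification with 10 (2.2 equiv, K2CO3, DMF) gives 21.

3. Step 12.
- What may go wrong: the acid may ionise the prenyl ethers, causing loss of prenyl, O-to-C migration, or ring closure onto a freed neighbouring hydroxyl. Forcing conditions may also open and reclose the pyranone (Wessely–Moser isomerisation), moving the methoxy group from C8 to C6.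
- Fallback (a fluoride-labile group on O7, so that only the very labile peri MOM group is left for acid): it sets out from 16 and comes back at 22.
- TIPSCl/imidazole gives the 7-O-TIPS ether F10.
- The sequence of step 10 gives the flavonol F11.
- Mitsunobu etherification with 3-methylbut-2-en-1-ol (PPh3, DIAD) is neutral enough to keep the silyl ether and gives the 3-O-prenyl ether F12.
- TBAF/AcOH gives the 7-phenol F13.
- The remaining 5-O-MOM group, activated by the peri C4 carbonyl, is removed with PPTS in MeOH at rt to give 22.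

**Further compounds**
F1 | step 8 | [2,4-bis(tert-butyldimethylsilyloxy)-3-methoxy-6-(methoxymethoxy)phenyl]lithium | COCOc1cc(O[Si](C)(C)C(C)(C)C)c(OC)c(O[Si](C)(C)C(C)(C)C)c1[Li]
F2 | step 8 | N-methoxy-N-methyl-3-[4-(prenyloxy)phenyl]prop-2-ynamide | CON(C)C(=O)C#Cc1ccc(OCC=C(C)C)cc1
F3 | step 8 | 1-[2,4-bis(tert-butyldimethylsilyloxy)-3-methoxy-6-(methoxymethoxy)phenyl]-3-[4-(prenyloxy)phenyl]prop-2-yn-1-one | COCOc1cc(O[Si](C)(C)C(C)(C)C)c(OC)c(O[Si](C)(C)C(C)(C)C)c1C(=O)C#Cc1ccc(OCC=C(C)C)cc1
F4 | step 8 | 1-[2,4-bis(tert-butyldimethylsilyloxy)-3-methoxy-6-(methoxymethoxy)phenyl]-3-(diethylamino)-3-[4-(prenyloxy)phenyl]prop-2-en-1-one | COCOc1cc(O[Si](C)(C)C(C)(C)C)c(OC)c(O[Si](C)(C)C(C)(C)C)c1C(=O)C=C(N(CC)CC)c1ccc(OCC=C(C)C)cc1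
F5 | step 10 | 1-(benzyloxy)-4-ethynylbenzene | C#Cc1ccc(OCc2ccccc2)cc1
F6 | step 10 | 4'-benzyloxy-7-hydroxy-8-methoxy-5-(methoxymethoxy)flavone | COCOc1cc(O)c(OC)c2oc(-c3ccc(OCc4ccccc4)cc3)cc(=O)c12
F7 | step 10 | 4'-benzyloxy-8-methoxy-5,7-bis(methoxymethoxy)flavone | COCOc1cc(OCOC)c2c(=O)cc(-c3ccc(OCc4ccccc4)cc3)oc2c1OC
F8 | step 10 | 4'-benzyloxy-3-hydroxy-8-methoxy-5,7-bis(methoxymethoxy)flavone | COCOc1cc(OCOC)c2c(=O)c(O)c(-c3ccc(OCc4ccccc4)cc3)oc2c1OC
F9 | step 10 | 3,4'-dihydroxy-8-methoxy-5,7-bis(methoxymethoxy)flavone | COCOc1cc(OCOC)c2c(=O)c(O)c(-c3ccc(O)cc3)oc2c1OC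
F10 | step 12 | 8-methoxy-5-(methoxymethoxy)-4'-(prenyloxy)-7-(triisopropylsilyloxy)flavone | COCOc1cc(O[Si](C(C)C)(C(C)C)C(C)C)c(OC)c2oc(-c3ccc(OCC=C(C)C)cc3)cc(=O)c12
F11 | step 12 | 3-hydroxy-8-methoxy-5-(methoxymethoxy)-4'-(prenyloxy)-7-(triisopropylsilyloxy)flavone | COCOc1cc(O[Si](C(C)C)(C(C)C)C(C)C)c(OC)c2oc(-c3ccc(OCC=C(C)C)cc3)c(O)c(=O)c12
F12 | step 12 | 8-methoxy-5-(methoxymethoxy)-3,4'-bis(prenyloxy)-7-(triisopropylsilyloxy)flavone | COCOc1cc(O[Si](C(C)C)(C(C)C)C(C)C)c(OC)c2oc(-c3ccc(OCC=C(C)C)cc3)c(OCC=C(C)C)c(=O)c12
F13 | step 12 | 7-hydroxy-8-methoxy-5-(methoxymethoxy)-3,4'-bis(prenyloxy)flavone | COCOc1cc(O)c(OC)c2oc(-c3ccc(OCC=C(C)C)cc3)c(OCC=C(C)C)c(=O)c12
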